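**Retrosynthetic overview**

1. Rings: A = para-phenylene, B = the ring with the free OH, C = meta-phenylene, D = quinone. Ring D is carried as a 1,4-dimethoxyarene and oxidised last, so all four six-membered rings are bought as benzenes and the only ring the route forms is the 18-membered macrocycle.
2. Key disconnection: the bond between the benzylic CH2 of the ring D–ring A ethano bridge and the ring A carbon para to the ether oxygen. It opens to a vinyl group on ring D and a C–Br bond on ring A; forward, hydroboration and B-alkyl Suzuki–Miyaura macrocyclization in one flask.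
3. Enabling feature: that CH2 is a primary sp3 carbon without a stereocentre, two atoms from ring D and bonded to an unhindered ring A carbon, so the bridge maps onto a terminal styrene. The ortho-linked ring D, meta-linked ring C and the two diaryl ether oxygens fold the open chain so that its ends can meet.
4. The ring C–ring B bridge is made the same way intermolecularly (styrene 4 plus aryl iodide 9, C–I before C–Br). The ethers come from a Chan–Lam coupling (A–O–B) and an SNAr reaction (C–O–D).
5. One formyl group on ring D does three jobs: it is installed by ortho-lithiation, activates the SNAr, and becomes the vinyl group of the key step.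

Key step: step 7

Remark: the target has no stereocentre and no stereogenic double bond, and the 18-membered cyclophane is taken as conformationally mobile, so no stereodescriptors are needed.

**Route**

Step 1
Reactants: 1 isovanillin (3-hydroxy-4-methoxybenzaldehyde); 2 4-bromophenylboronic acid
Product: 3 3-(4-bromophenoxy)-4-methoxybenzaldehyde
Conditions: Cu(OAc)2 (20 mol %), pyridine, 4 Å MS, CH2Cl2, O2 (1 atm), rt
Reagents that add atoms: none
Why: Chan–Lam O-arylation of the phenol by the arylboronic acid at room temperature should leave the aldehyde and the C–Br bond of ring A untouched, since the copper catalyst does not insert into aryl bromides under these conditions.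

Step 2
Reactants: 3 3-(4-bromophenoxy)-4-methoxybenzaldehyde
Product: 4 2-(4-bromophenoxy)-4-ethenyl-1-methoxybenzene
Conditions: MePPh3Br, KOtBu, THF, 0 °C → rt
Reagents that add atoms: methyltriphenylphosphonium bromide, C[P+](c1ccccc1)(c1ccccc1)c1ccccc1.[Br-]
Why: Wittig methylenation of an unhindered aromatic aldehyde by the non-stabilised ylide is reliable and inert to the aryl bromide and the ethers.

Step 3
Reactants: 5 2-fluoro-1,4-dimethoxybenzene
Product: 7 2-fluoro-3,6-dimethoxybenzaldehyde, via aryllithium 6 (not isolated)
Conditions: n-BuLi, THF, −78 °C; DMF, −78 °C → rt; aq. HCl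
Reagents that add atoms: N,N-dimethylformamide, CN(C)C=O
Why: directed ortho-metalation should take place at the one C–H flanked by fluorine and a methoxy group, the most acidic site, and formylation of the aryllithium at −78 °C should outrun loss of LiF to the aryne.

Step 4
Reactants: 7 2-fluoro-3,6-dimethoxybenzaldehyde; 8 3-iodophenol
Product: 9 2-(3-iodophenoxy)-3,6-dimethoxybenzaldehyde
Conditions: K2CO3, DMF, 110 °C
Reagents that add atoms: none
Why: nucleophilic aromatic substitution (addition–elimination) of the fluoride ortho to the formyl group by the phenoxide should proceed because the aldehyde stabilises the Meisenheimer intermediate, and without a transition metal the C–I bond is retained.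

Step 5
Reactants: 4 2-(4-bromophenoxy)-4-ethenyl-1-methoxybenzene; 9 2-(3-iodophenoxy)-3,6-dimethoxybenzaldehyde
Product: 11 2-(3-{2-[3-(4-bromophenoxy)-4-methoxyphenyl]ethyl}phenoxy)-3,6-dimethoxybenzaldehyde, via B-alkyl borabicyclononane 10 (not isolated)
Conditions: 4, 9-BBN (1.05 equiv), THF, 0 °C → rt; then Cs2CO3, H2O, 9 (1.1 equiv), Pd(dppf)Cl2 (5 mol %), AsPh3 (5 mol %), DMF, rt
Reagents that add atoms: none
Why: anti-Markovnikov hydroboration of the styrene followed by B-alkyl Suzuki–Miyaura coupling should join rings B and C, because at room temperature zerovalent palladium inserts into the C–I bond of 9 much faster than into the electron-rich C–Br bond of ring A, and residual B–H is destroyed by the aqueous base before the aldehyde is added.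

Step 6
Reactants: 11 2-(3-{2-[3-(4-bromophenoxy)-4-methoxyphenyl]ethyl}phenoxy)-3,6-dimethoxybenzaldehyde
Product: 12 2-(3-{2-[3-(4-bromophenoxy)-4-methoxyphenyl]ethyl}phenoxy)-3-ethenyl-1,4-dimethoxybenzene
Conditions: MePPh3Br, KOtBu, THF, 0 °C → rt
Reagents that add atoms: methyltriphenylphosphonium bromide, C[P+](c1ccccc1)(c1ccccc1)c1ccccc1.[Br-]
Why: Wittig methylenation with the small non-stabilised ylide should tolerate the two ortho substituents of the non-enolisable aldehyde and leave the aryl bromide intact.

Step 7
Reactants: 12 2-(3-{2-[3-(4-bromophenoxy)-4-methoxyphenyl]ethyl}phenoxy)-3-ethenyl-1,4-dimethoxybenzene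
Product: 14 marchantinquinol tri-O-methyl ether (the 18-membered cyclophane of the target with ring D as 1,4-dimethoxybenzene and the ring B hydroxyl as methyl ether), via B-alkyl borabicyclononane 13 (not isolated)
Conditions: 9-BBN (2 equiv), THF, rt → 45 °C; then syringe-pump addition to Pd(dppf)Cl2 (15 mol %), AsPh3 (15 mol %), Cs2CO3, DMF/THF/H2O, 60 °C, final concentration ca. 2 mM
Reagents that add atoms: none
Why: 9-BBN adds across the ring D vinyl group with anti-Markovnikov regiochemistry to give the primary alkylborane 13; zerovalent palladium then inserts into the only C–Br bond (ring A, para to the ether oxygen), the base-activated borate transfers the primary alkyl group to the arylpalladium bromide, and reductive elimination forms the CH2–aryl bond. The closest known reaction type is the B-alkyl Suzuki–Miyaura macrocyclization used for cyclophanes and macrolides. The 18-membered ring closes end-to-end through a large palladacycle that holds the alkyl and aryl termini cis on divalent palladium, so no small-ring strain applies, no stereocentre is created and the sp3 bridge arrives at its final oxidation level. Three selectivities are needed: terminal hydroboration (secured by the bulk of 9-BBN on a monosubstituted alkene whose internal carbon is shielded by two ortho oxygens), ring closure over oligomerization (secured by slow addition at millimolar concentration and by the folded chain, in which ortho-linked ring D, meta-linked ring C and two bent diaryl ether hinges bring the ends together), and reductive elimination over β-hydride elimination (secured by the wide bite angle of dppf). The aryl methyl ethers and diaryl ethers are inert to both stages.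

Step 8
Reactants: 14 marchantinquinol tri-O-methyl ether
Product: 16 marchantinquinone, via macrocyclic hydroquinone 15 (not isolated)
Conditions: BBr3, CH2Cl2, −78 °C → rt; H2O, extraction under argon; then Ag2O, Na2SO4, Et2O/THF, rt
Reagents that add atoms: none
Why: Lewis acid cleavage of the three aryl methyl ethers by BBr3 (diaryl ethers are inert) should give the triphenol, and Ag2O should oxidise only the electron-rich hydroquinone of ring D to the quinone, leaving the isolated mono-phenol of ring B untouched.

**Compound list**

1 | isovanillin (3-hydroxy-4-methoxybenzaldehyde) | COc1ccc(C=O)cc1O | starting material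
2 | 4-bromophenylboronic acid | OB(O)c1ccc(Br)cc1 | starting material
3 | 3-(4-bromophenoxy)-4-methoxybenzaldehyde | COc1ccc(C=O)cc1Oc1ccc(Br)cc1 | intermediate
4 | 2-(4-bromophenoxy)-4-ethenyl-1-methoxybenzene | COc1ccc(C=C)cc1Oc1ccc(Br)cc1 | intermediate
5 | 2-fluoro-1,4-dimethoxybenzene | COc1ccc(OC)c(F)c1 | starting material
6 | (2-fluoro-3,6-dimethoxyphenyl)lithium | [Li]c1c(F)c(OC)ccc1OC | intermediate
7 | 2-fluoro-3,6-dimethoxybenzaldehyde | O=Cc1c(F)c(OC)ccc1OC | intermediate
8 | 3-iodophenol | Oc1cccc(I)c1 | starting material
9 | 2-(3-iodophenoxy)-3,6-dimethoxybenzaldehyde | O=Cc1c(Oc2cccc(I)c2)c(OC)ccc1OC | intermediate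
10 | 9-{2-[3-(4-bromophenoxy)-4-methoxyphenyl]ethyl}-9-borabicyclo[3.3.1]nonane | COc1ccc(CCB2C3CCCC2CCC3)cc1Oc1ccc(Br)cc1 | intermediate
11 | 2-(3-{2-[3-(4-bromophenoxy)-4-methoxyphenyl]ethyl}phenoxy)-3,6-dimethoxybenzaldehyde | O=Cc1c(Oc2cccc(CCc3ccc(OC)c(Oc4ccc(Br)cc4)c3)c2)c(OC)ccc1OC | intermediate
12 | 2-(3-{2-[3-(4-bromophenoxy)-4-methoxyphenyl]ethyl}phenoxy)-3-ethenyl-1,4-dimethoxybenzene | C=Cc1c(Oc2cccc(CCc3ccc(OC)c(Oc4ccc(Br)cc4)c3)c2)c(OC)ccc1OC | intermediate
13 | 9-{2-[2-(3-{2-[3-(4-bromophenoxy)-4-methoxyphenyl]ethyl}phenoxy)-3,6-dimethoxyphenyl]ethyl}-9-borabicyclo[3.3.1]nonane | COc1ccc(OC)c(Oc2cccc(CCc3ccc(OC)c(Oc4ccc(Br)cc4)c3)c2)c1CCB1C2CCCC1CCC2 | intermediate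
14 | marchantinquinol tri-O-methyl ether (18-membered cyclophane; ring D 1,4-dimethoxy; ring B OMe) | COc1ccc(OC)c2c1CCc1ccc(cc1)Oc1cc(ccc1OC)CCc1cccc(c1)O2 | intermediate
15 | marchantinquinol (macrocyclic hydroquinone; ring D 1,4-dihydroxy; ring B OH) | Oc1ccc(O)c2c1CCc1ccc(cc1)Oc1cc(ccc1O)CCc1cccc(c1)O2 | intermediate
16 | marchantinquinone | O=C1C=CC(=O)C2=C1CCc1ccc(cc1)Oc1cc(ccc1O)CCc1cccc(c1)O2 | target

**Summary**

Total step count: 8. Longest linear sequence: 6 steps (steps 3, 4, 5, 6, 7 and 8, from 5 to 16).

Steps most likely to fail:

Step 7. The ring closure may lose to intermolecular coupling, or the alkylborane may be consumed by protodeboronation or β-hydride elimination before it transmetalates. Fallback: setting out from styrene 12, an intramolecular Mizoroki–Heck reaction (Pd(OAc)2, P(o-tol)3, K2CO3, n-Bu4NBr, DMF, 100 °C, high dilution) would form the same ring A–carbon bond at the alkene oxidation level, with no borane involved, and give the macrocyclic stilbene F1. The E isomer is expected from syn insertion and syn β-hydride elimination, and either geometry converges in the next operation. Hydrogenation of F1 (H2, Pd/C, EtOAc) would come back to the route at 14.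

Step 5. Discrimination between the C–I and C–Br bonds may be incomplete, so that the borane couples through ring A and oligomerises, or residual borane may reduce the aldehyde. Fallback: setting out from aldehyde 3, a Wittig reaction with the ylide of (3-hydroxybenzyl)triphenylphosphonium bromide (KOtBu in excess, THF) would give the stilbene phenol 3-{2-[3-(4-bromophenoxy)-4-methoxyphenyl]ethenyl}phenol F2 as a mixture of alkene isomers. Diimide reduction (TsNHNH2, NaOAc, THF/H2O, reflux) spares the aryl bromide and would give the bibenzyl phenol 3-{2-[3-(4-bromophenoxy)-4-methoxyphenyl]ethyl}phenol F3. SNAr of F3 on fluoroaldehyde 7 (K2CO3, DMF, 110 °C) would come back to the route at 11, with no palladium used before the key step.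

Step 4. The addition–elimination may be sluggish because the two methoxy groups lower the electrophilicity of the fluoroarene and the phenoxide is a weak nucleophile. Fallback: setting out from 7, the fluoride would be displaced by the much more nucleophilic alkoxide of 2-(methylsulfonyl)ethanol (NaH, DMF, 0 °C → rt) to give 3,6-dimethoxy-2-[2-(methylsulfonyl)ethoxy]benzaldehyde F4, which eliminates in the same flask to 2-hydroxy-3,6-dimethoxybenzaldehyde F5. The roles of the two rings are then reversed: Chan–Lam coupling of F5 with 3-iodophenylboronic acid (Cu(OAc)2, pyridine, 4 Å MS, CH2Cl2, air, rt) would come back to the route at 9.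

Further compounds
F1 | step 7 | (E)-stilbene macrocycle (14 with a CH=CH bridge between rings D and A) | COc1ccc(OC)c2c1/C=C/c1ccc(cc1)Oc1cc(ccc1OC)CCc1cccc(c1)O2
F2 | step 5 | 3-{(E)-2-[3-(4-bromophenoxy)-4-methoxyphenyl]ethenyl}phenol (E isomer drawn) | COc1ccc(/C=C/c2cccc(O)c2)cc1Oc1ccc(Br)cc1
F3 | step 5 | 3-{2-[3-(4-bromophenoxy)-4-methoxyphenyl]ethyl}phenol | COc1ccc(CCc2cccc(O)c2)cc1Oc1ccc(Br)cc1
F4 | step 4 | 3,6-dimethoxy-2-[2-(methylsulfonyl)ethoxy]benzaldehyde | O=Cc1c(OCCS(C)(=O)=O)c(OC)ccc1OC
F5 | step 4 | 2-hydroxy-3,6-dimethoxybenzaldehyde | O=Cc1c(O)c(OC)ccc1OC
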